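**Plan**

- Retrosynthesis: the two sulfate O–S bonds (O7 and O4') are cut first, then the two benzyl ethers. Ring B is then cut across C1'–C2' and C5'–C6', which leads back to a chromone carrying a terminal alkyne at C2 and a 1-methoxy-3-silyloxybutadiene.
- Enabling feature: ring B is a benzene with only two substituents, the chromone C2 on C1' and an oxygen on C4', in a para relation. A terminal alkyne polarised by the C4 carbonyl and a 1-alkoxy-3-silyloxydiene deliver exactly this pattern after loss of methanol.
- Further cuts: the alkyne carbon comes from a C2 aldehyde by one-carbon homologation, the pyranone (O1–C2 and C2–C3) from a 2-hydroxyacetophenone and diethyl oxalate, and the C6 oxygen from para-hydroxylation of phloroacetophenone dibenzyl ether.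
- Forward order: ring A is bought and adjusted (steps 1–3), ring C is closed in step 4, ring B is built in step 8, and debenzylation and 7,4'-selective sulfation finish the route.
- Stereochemistry: the target has no stereocentre and no stereogenic double bond. The one sp3 centre of the cycloadduct is lost on aromatisation.

Key step: step 8

Remark: the target is taken as the free bis(hydrogen sulfate) as drawn. Aryl hydrogen sulfates hydrolyse readily in acid, so the free acid would be released from its pyridinium salt by cold cation exchange and freeze-dried at once.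

**Route**

Step 1
Reactants: 1 2',4',6'-trihydroxyacetophenone
Product: 2 1-[2,4-bis(benzyloxy)-6-hydroxyphenyl]ethanone
Conditions: BnBr (2.1 equiv), K2CO3, DMF, 25 °C
Reagents that add atoms: benzyl bromide, BrCc1ccccc1
Why: Williamson etherification in which the 4-OH and one ortho OH are alkylated while the remaining ortho OH, hydrogen-bonded to the acetyl carbonyl, is far less nucleophilic, so two equivalents of halide should stop at the dibenzyl ether.

Step 2
Reactants: 2 1-[2,4-bis(benzyloxy)-6-hydroxyphenyl]ethanone
Product: 4 1-[2,4-bis(benzyloxy)-3,6-dihydroxyphenyl]ethanone, via potassium aryl sulfate 3 (not isolated)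
Conditions: K2S2O8, aq KOH, pyridine, 0 to 25 °C; then aq HCl (pH 1), 80 °C
Reagents that add atoms: potassium peroxydisulfate, [K+].[K+].[O-]S(=O)(=O)OOS(=O)(=O)[O-]
Why: Elbs persulfate oxidation, in which the phenoxide attacks a peroxide oxygen through the only free carbon para to O− (ring C3) to give aryl sulfate 3, which warm dilute acid hydrolyses to the hydroquinone while the benzyl ethers persist.

Step 3
Reactants: 4 1-[2,4-bis(benzyloxy)-3,6-dihydroxyphenyl]ethanone
Product: 5 1-[2,4-bis(benzyloxy)-6-hydroxy-3-methoxyphenyl]ethanone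
Conditions: MeI (1.1 equiv), K2CO3, acetone, 40 °C
Reagents that add atoms: iodomethane, CI
Why: Selective Williamson methylation, since the new 3-OH is free whereas the 6-OH is locked in a hydrogen bond to the acetyl group, so one equivalent of MeI should methylate O3 only.

Step 4
Reactants: 5 1-[2,4-bis(benzyloxy)-6-hydroxy-3-methoxyphenyl]ethanone; 6 diethyl oxalate
Product: 8 ethyl 5,7-bis(benzyloxy)-6-methoxy-4-oxo-4H-chromene-2-carboxylate, via diketo ester 7 (not isolated)
Conditions: NaOEt, EtOH, 70 °C; then HCl, EtOH, 50 °C
Reagents that add atoms: none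
Why: Crossed Claisen condensation of the methyl ketone enolate with the non-enolisable oxalate followed by acid-catalysed cyclodehydration of the phenol onto the α-keto ester carbonyl, the standard entry to chromone-2-carboxylates.

Step 5
Reactants: 8 ethyl 5,7-bis(benzyloxy)-6-methoxy-4-oxo-4H-chromene-2-carboxylate
Product: 9 5,7-bis(benzyloxy)-2-(hydroxymethyl)-6-methoxy-4H-chromen-4-one
Conditions: NaBH4, MeOH/THF, 0 °C
Reagents that add atoms: none
Why: Chemoselective borohydride reduction, because the C2 ester is activated by the ring oxygen and the enone and is reduced at 0 °C faster than the vinylogous-ester C4 carbonyl, as is known for chromone-2-carboxylates.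

Step 6
Reactants: 9 5,7-bis(benzyloxy)-2-(hydroxymethyl)-6-methoxy-4H-chromen-4-one
Product: 10 5,7-bis(benzyloxy)-6-methoxy-4-oxo-4H-chromene-2-carbaldehyde
Conditions: Dess–Martin periodinane, CH2Cl2, 25 °C
Reagents that add atoms: none
Why: Dess–Martin oxidation of the allylic-type primary alcohol under neutral conditions that leave the benzyl ethers and the pyranone untouched and cannot over-oxidise.

Step 7
Reactants: 10 5,7-bis(benzyloxy)-6-methoxy-4-oxo-4H-chromene-2-carbaldehyde; 11 dimethyl (1-diazo-2-oxopropyl)phosphonate
Product: 12 5,7-bis(benzyloxy)-2-ethynyl-6-methoxy-4H-chromen-4-one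
Conditions: K2CO3, MeOH/THF, 0 °C, short reaction time
Reagents that add atoms: none
Why: Seyferth–Gilbert homologation in the Ohira–Bestmann variant, in which methanolysis of 11 gives the diazomethylphosphonate anion that adds to the aldehyde, and elimination of phosphate, loss of N2 and a 1,2-hydride shift of the alkylidene carbene give the terminal alkyne.

Step 8
Reactants: 12 5,7-bis(benzyloxy)-2-ethynyl-6-methoxy-4H-chromen-4-one; 13 (E)-1-methoxy-3-(trimethylsilyloxy)buta-1,3-diene
Product: 15 5,7-bis(benzyloxy)-2-(4-hydroxyphenyl)-6-methoxy-4H-chromen-4-one, via cyclohexadiene cycloadduct 14 (not isolated)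
Conditions: 13 (4 equiv), BHT (cat.), toluene, 110 °C, sealed tube; then 1 M HCl, THF, 25 °C
Reagents that add atoms: none
Why: Proposed new method: the alkyne of 12 is conjugated through C2=C3 to the C4 carbonyl (a vinylogous ynone), which lowers its LUMO and places the largest alkyne coefficient on the terminal carbon, so a thermal, concerted but asynchronous (4+2) cycloaddition with the electron-rich diene 13, whose largest HOMO coefficient sits on its unsubstituted terminus, should be feasible. The closest known reaction type is the Diels–Alder reaction of 1-alkoxy-3-silyloxybutadienes with acetylenic ketones and propiolates followed by loss of alcohol to give para-acylphenols; the new element is that the activating carbonyl is one vinylogous position further away. Ring B closes by this intermolecular (4+2) annulation, C1'–C2' and C5'–C6' forming together to give cyclohexa-1,4-diene 14, and dilute acid then cleaves the silyl enol ether, eliminates methanol and lets the dienone tautomerise to the phenol. No stereocentre results, since the CH(OMe) centre of 14 forms as a racemate and is destroyed on aromatisation. The step needs para regioselectivity and selectivity for the alkyne over the C2=C3 bond and over conjugate addition at C2; the first follows from bonding of the nucleophilic diene terminus to the electrophilic terminal alkyne carbon, the second from the unhindered terminal alkyne against the fully substituted, oxygen-donated C2, and Lewis acids are avoided so that no benzopyrylium-type addition at C2 competes.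

Step 9
Reactants: 15 5,7-bis(benzyloxy)-2-(4-hydroxyphenyl)-6-methoxy-4H-chromen-4-one
Product: 16 hispidulin, 5,7-dihydroxy-2-(4-hydroxyphenyl)-6-methoxy-4H-chromen-4-one
Conditions: H2 (1 atm), 10% Pd/C, EtOAc/MeOH, 25 °C
Reagents that add atoms: none
Why: Catalytic hydrogenolysis of the two benzyl aryl ethers, which at 1 atm is faster than reduction of the flavone C2=C3 bond, so the reaction is stopped after uptake of two equivalents of H2.

Step 10
Reactants: 16 hispidulin
Product: 17 hispidulin 7,4'-disulfate, 5-hydroxy-6-methoxy-4-oxo-2-[4-(sulfooxy)phenyl]-4H-chromen-7-yl hydrogen sulfate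
Conditions: SO3·pyridine (3 equiv), pyridine, 25 °C; then Dowex 50WX8 (H+ form), H2O, 0 °C, freeze-drying
Reagents that add atoms: sulfur trioxide–pyridine complex, [O-]S(=O)(=O)[n+]1ccccc1
Why: O-Sulfation with the SO3–pyridine complex, in which the acidic 7-OH and the 4'-OH react while the 5-OH is deactivated by its hydrogen bond to the C4 carbonyl and by the flanking 6-OMe, so a small excess of reagent should stop at the 7,4'-disulfate.

**Compound list**

1 | 2',4',6'-trihydroxyacetophenone | CC(=O)c1c(O)cc(O)cc1O | starting material
2 | 1-[2,4-bis(benzyloxy)-6-hydroxyphenyl]ethanone | CC(=O)c1c(O)cc(OCc2ccccc2)cc1OCc1ccccc1 | intermediate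
3 | potassium 3-acetyl-2,6-bis(benzyloxy)-4-hydroxyphenyl sulfate | CC(=O)c1c(O)cc(OCc2ccccc2)c(OS(=O)(=O)[O-])c1OCc1ccccc1.[K+] | intermediate (not isolated)
4 | 1-[2,4-bis(benzyloxy)-3,6-dihydroxyphenyl]ethanone | CC(=O)c1c(O)cc(OCc2ccccc2)c(O)c1OCc1ccccc1 | intermediate
5 | 1-[2,4-bis(benzyloxy)-6-hydroxy-3-methoxyphenyl]ethanone | COc1c(OCc2ccccc2)cc(O)c(C(C)=O)c1OCc1ccccc1 | intermediate
6 | diethyl oxalate | CCOC(=O)C(=O)OCC | starting material
7 | ethyl 4-[2,4-bis(benzyloxy)-6-hydroxy-3-methoxyphenyl]-2,4-dioxobutanoate | CCOC(=O)C(=O)CC(=O)c1c(O)cc(OCc2ccccc2)c(OC)c1OCc1ccccc1 | intermediate (not isolated)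
8 | ethyl 5,7-bis(benzyloxy)-6-methoxy-4-oxo-4H-chromene-2-carboxylate | CCOC(=O)c1cc(=O)c2c(OCc3ccccc3)c(OC)c(OCc3ccccc3)cc2o1 | intermediate
9 | 5,7-bis(benzyloxy)-2-(hydroxymethyl)-6-methoxy-4H-chromen-4-one | COc1c(OCc2ccccc2)cc2oc(CO)cc(=O)c2c1OCc1ccccc1 | intermediate
10 | 5,7-bis(benzyloxy)-6-methoxy-4-oxo-4H-chromene-2-carbaldehyde | COc1c(OCc2ccccc2)cc2oc(C=O)cc(=O)c2c1OCc1ccccc1 | intermediate
11 | dimethyl (1-diazo-2-oxopropyl)phosphonate | COP(=O)(OC)C(=[N+]=[N-])C(C)=O | starting material
12 | 5,7-bis(benzyloxy)-2-ethynyl-6-methoxy-4H-chromen-4-one | COc1c(OCc2ccccc2)cc2oc(C#C)cc(=O)c2c1OCc1ccccc1 | intermediate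
13 | (E)-1-methoxy-3-(trimethylsilyloxy)buta-1,3-diene | CO/C=C/C(=C)O[Si](C)(C)C | starting material
14 | 5,7-bis(benzyloxy)-6-methoxy-2-[6-methoxy-4-(trimethylsilyloxy)cyclohexa-1,4-dien-1-yl]-4H-chromen-4-one (racemic) | COC1C=C(O[Si](C)(C)C)CC=C1c1cc(=O)c2c(OCc3ccccc3)c(OC)c(OCc3ccccc3)cc2o1 | intermediate (not isolated)
15 | 5,7-bis(benzyloxy)-2-(4-hydroxyphenyl)-6-methoxy-4H-chromen-4-one | COc1c(OCc2ccccc2)cc2oc(-c3ccc(O)cc3)cc(=O)c2c1OCc1ccccc1 | intermediate
16 | hispidulin, 5,7-dihydroxy-2-(4-hydroxyphenyl)-6-methoxy-4H-chromen-4-one | COc1c(O)cc2oc(-c3ccc(O)cc3)cc(=O)c2c1O | intermediate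
17 | hispidulin 7,4'-disulfate | COc1c(OS(=O)(=O)O)cc2oc(-c3ccc(OS(=O)(=O)O)cc3)cc(=O)c2c1O | target

**Step count**

Total steps: 10. Longest linear sequence: 10 steps (1 to 17).

**Steps most likely to fail**

Step 8. The vinylogously activated alkyne may react too slowly, so that the diene polymerises or hydrolyses before cycloaddition, or the diene may add in a stepwise conjugate manner at C2 instead. The fallback gives up the cycloaddition and builds ring B by known Baker–Venkataraman chemistry, setting out from ketone 5. Acylation of its free 6-OH with 4-(benzyloxy)benzoyl chloride in pyridine at 25 °C would give the aryl ester 2-acetyl-3,5-bis(benzyloxy)-4-methoxyphenyl 4-(benzyloxy)benzoate F1. Rearrangement with KOH in pyridine at 50 °C would give the diketone 1-[2,4-bis(benzyloxy)-6-hydroxy-3-methoxyphenyl]-3-[4-(benzyloxy)phenyl]propane-1,3-dione F2. Cyclodehydration with catalytic H2SO4 in AcOH at 60 °C would give the flavone 5,7-bis(benzyloxy)-2-[4-(benzyloxy)phenyl]-6-methoxy-4H-chromen-4-one F3. Hydrogenolysis of all three benzyl ethers (H2, 10% Pd/C) comes back to the route at 16.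

Step 7. Methoxide may add in conjugate fashion to the electron-poor aldehyde or to the product alkyne, and the pyranone ring may open under the basic methanolic conditions. The fallback avoids methanol and the diazo reagent and sets out from aldehyde 10. Wittig bromomethylenation with Ph3P=CHBr, made from (bromomethyl)triphenylphosphonium bromide and KOt-Bu in THF at −78 °C, would give the bromoalkene 5,7-bis(benzyloxy)-2-[(Z)-2-bromoethenyl]-6-methoxy-4H-chromen-4-one F4. Anti-elimination of HBr with KOt-Bu in THF at −78 to 0 °C comes back to the route at 12.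

Step 2. The oxidation site lies between two benzyloxy groups, so conversion may be low; the hydroquinone may also be over-oxidised, and a benzyl ether may be lost during acidic hydrolysis of the sulfate. The fallback replaces the persulfate route by oxidation to the quinone and reduction, setting out from phenol 2. Teuber oxidation with ON(SO3K)2 in aqueous KH2PO4/acetone at 25 °C would give the para-quinone 2-acetyl-3,5-bis(benzyloxy)cyclohexa-2,5-diene-1,4-dione F5. Reduction with Na2S2O4 in EtOAc/H2O comes back to the route at 4.

**Further compounds**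

F1 | step 8 | 2-acetyl-3,5-bis(benzyloxy)-4-methoxyphenyl 4-(benzyloxy)benzoate | COc1c(OCc2ccccc2)cc(OC(=O)c2ccc(OCc3ccccc3)cc2)c(C(C)=O)c1OCc1ccccc1
F2 | step 8 | 1-[2,4-bis(benzyloxy)-6-hydroxy-3-methoxyphenyl]-3-[4-(benzyloxy)phenyl]propane-1,3-dione | COc1c(OCc2ccccc2)cc(O)c(C(=O)CC(=O)c2ccc(OCc3ccccc3)cc2)c1OCc1ccccc1
F3 | step 8 | 5,7-bis(benzyloxy)-2-[4-(benzyloxy)phenyl]-6-methoxy-4H-chromen-4-one | COc1c(OCc2ccccc2)cc2oc(-c3ccc(OCc4ccccc4)cc3)cc(=O)c2c1OCc1ccccc1
F4 | step 7 | 5,7-bis(benzyloxy)-2-[(Z)-2-bromoethenyl]-6-methoxy-4H-chromen-4-one | COc1c(OCc2ccccc2)cc2oc(/C=C\Br)cc(=O)c2c1OCc1ccccc1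
F5 | step 2 | 2-acetyl-3,5-bis(benzyloxy)cyclohexa-2,5-diene-1,4-dione | CC(=O)C1=C(OCc2ccccc2)C(=O)C(OCc2ccccc2)=CC1=O
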